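The product in question is the mono adduct, which a substrate molecule becomes on taking one coupling partner and ceases to be on taking a second, so it is made and used in the same flask.

the same everywhere: substrate 13 mM

| charge | coupling partner | capture agent | remark | time |
|---|---|---|---|---|
| gamma | 8.7 mM | 0.65 mM | run made earlier |  |
| theta | 23 mM | 0.65 mM | run made earlier |  |
| grey | 19.5 mM | 0.650 mM |  | 10 h |
| green | 6.50 mM | 0.650 mM |  | 10 h |

| run | time / h | mono adduct / % | triple product / % |
|---|---|---|---|
| gamma | 0.333 | 22.4 | 0.6 |
| gamma | 1.00 | 28.1 | 3.1 |
| gamma | 2.00 | 28.4 | 3.3 |
| gamma | 2.50 | 28.5 | 3.4 |
| gamma | 4.00 | 28.9 | 3.3 |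
| gamma | 5.00 | 28.5 | 2.5 |
| theta | 0.333 | 34.3 | 7.4 |
| theta | 1.00 | 30.2 | 14.1 |
| theta | 2.00 | 27.8 | 15.7 |
| theta | 2.50 | 28.0 | 16.6 |
| theta | 4.00 | 27.6 | 15.6 |
| theta | 5.00 | 27.8 | 15.9 |

(standard deviation of a reading: 0.5 percentage points)

- in percentages every species weighs as the substrate in it: one homo dimer counts as two
- the numbers in the tables scatter by 0.5 percentage points (one standard deviation)
- reactions considered so far: coupling partner + mono adduct -> bis adduct + released group; substrate + coupling partner -> mono adduct + released group; 2 substrate -> homo dimer; coupling partner + triple product -> tetra adduct + released group; mono adduct + capture agent -> trapped intermediate; triple product <-> isomer of the product; coupling partner + bis adduct -> triple product + released group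

- which of these holds the largest part of the substrate at the end of grey (substrate / mono adduct / triple product / bis adduct / tetra adduct)
- which of these holds the largest part of the substrate at the end of green (substrate / mono adduct / triple product / bis adduct / tetra adduct)
- mono adduct at the end of grey, in percent of the substrate charged

The earlier readings look contradictory: theta got 2.64 times the partner of gamma, yet at 5.00 h the mono adduct reads 28.5% in gamma and 27.8% in theta. I follow one substrate molecule. At each fork it catches a partner or it doesn't, and if the steps run about equally fast, as I assume, the number caught is random with mean τ = c(coupling partner)/c(substrate), and the chance of exactly one is τ·exp(−τ). That curve rises up to τ of one and falls beyond it. Gamma at 0.669 and theta at 1.77 lie on opposite sides, giving 34.3% and 30.2%, so two different charges give close shares. The capture agent can remove mono adduct up to its charge, 5.00% of the substrate. Taking all of that off gives 29.3% for gamma, near its reading, and 25.2% for theta, which its reading exceeds.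

For grey τ is 1.50, so its one-partner share, the chance of exactly one partner, is 33.5%, and I expect the mono adduct between 28.5% and that value. The forecast commits to 29.5%, and names mono adduct for grey and substrate for green as holding most: “After the trap correction, mono is about 29.5 and still the largest.”

Grey gives 30.5% of mono adduct, ahead of substrate at 24.4%, and green keeps 58.6% as substrate. The step making the mono adduct and the step turning it into bis adduct have constants of 0.044 /M/s and 0.046 /M/s. The one-partner share of 33.5% stands 3 percentage points above the result, and 5.00% lies trapped, so the result falls inside the range I expected.

    coupling partner + mono adduct → bis adduct + released group (k = 0.0460 /M/s)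
    substrate + coupling partner → mono adduct + released group (k = 0.0440 /M/s)
    2 substrate → homo dimer (k = 9.70 × 10⁻⁵ /M/s)
    coupling partner + triple product → tetra adduct + released group (k = 0.0230 /M/s)
    mono adduct + capture agent → trapped intermediate (k = 0.130 /M/s)
    triple product ⇌ isomer of the product (K = 1.20, k = 0.00180 /s)
    coupling partner + bis adduct → triple product + released group (k = 0.190 /M/s)

The neighbour flask, grey with 2.6 mM of capture agent, has the same one-partner share, and its capture charge is 20.0% of the substrate, so I expect the mono adduct between 13.5% and 33.5%. The computed flask gives 20.8%, with 20.0% trapped.

The data stem from a simulated flask with constants of no real substance; noise was put on by code.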